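**Retrosynthetic overview**
- The strategy rests on spiro carbon C6 and the two adjacent stereocentres of ring B, C8 (CHBr) and C9 (C(CH3)Cl). With C9 as a tertiary carbinol and C8 bearing an acetyl group, they are the intramolecular aldol of two identical 3-oxobutyl arms on C6, and C6 holds no stereochemical information until one arm has reacted.
- Ring A comes first, from dimedone isobutyl ether. Both arms enter at the neopentyl carbon C6 as allyl groups and are then taken to 3-oxobutyl. Ring B closes second, by the desymmetrizing amine-catalysed aldol (C8–C9 bond).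
- C8–Br is traced to the acetyl group (Baeyer–Villiger with retention, then bromide opening of the 8,9-cyclic sulfate with inversion). C9–Cl is traced to the tertiary alcohol (ionisation, bromonium ion, chloride trans to bromine).
- Ring A is finished last, because the axial C8 bromine then fixes the ring A conformation: C4–Br by γ-bromination of the vinylogous ester, C1=CH2 by titanium methylenation and enol ether hydrolysis, C3–OH by hydride reduction cis to bromine.

Key step: step 8

Assumption: one of the two pseudoenantiomeric cinchona amines is taken to select the arm that leads to (6R)-14; which of them does so is not assigned in advance.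

**Route**

Step 1
Reactants: 1 dimedone; 2 2-methylpropan-1-ol
Product: 3 5,5-dimethyl-3-(2-methylpropoxy)cyclohex-2-en-1-one
Conditions: TsOH·H2O (cat.), toluene, reflux, Dean–Stark
Reagents that add atoms: none
Why: Acid-catalysed O-alkylation of the cyclic 1,3-diketone with azeotropic removal of water gives the vinylogous ester, which tells C1 from C3 and blocks C2.

Step 2
Reactants: 3 5,5-dimethyl-3-(2-methylpropoxy)cyclohex-2-en-1-one; 4 allyl bromide
Product: 6 5,5-dimethyl-3-(2-methylpropoxy)-6-(prop-2-en-1-yl)cyclohex-2-en-1-one (racemic), via lithium enolate 5 (not isolated)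
Conditions: LiN(i-Pr)2, THF, −78 °C; then 4, −78 °C → rt
Reagents that add atoms: none
Why: Kinetic deprotonation of a 3-alkoxy enone takes place at the α′ carbon C6 (Stork–Danheiser alkylation), and the cross-conjugated enolate is C-allylated by the reactive allylic bromide.

Step 3
Reactants: 6 5,5-dimethyl-3-(2-methylpropoxy)-6-(prop-2-en-1-yl)cyclohex-2-en-1-one; 4 allyl bromide
Product: 8 5,5-dimethyl-3-(2-methylpropoxy)-6,6-di(prop-2-en-1-yl)cyclohex-2-en-1-one, via lithium enolate 7 (not isolated)
Conditions: LiN(i-Pr)2, THF, −78 → 0 °C; then 4, DMPU, 0 °C → rt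
Reagents that add atoms: none
Why: This bond makes a quaternary carbon next to the quaternary C5, so a small, reactive allylic halide is used on the tetrasubstituted lithium enolate (enolate allylation); any O-allyl dienyl ether returns to 8 by Claisen rearrangement on warming, and with two identical arms no stereocentre arises.

Step 4
Reactants: 8 5,5-dimethyl-3-(2-methylpropoxy)-6,6-di(prop-2-en-1-yl)cyclohex-2-en-1-one
Product: 10 6,6-bis(3-hydroxypropyl)-5,5-dimethyl-3-(2-methylpropoxy)cyclohex-2-en-1-one, via bis(9-BBN) adduct 9 (not isolated)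
Conditions: 9-BBN, THF, 0 °C → rt; then H2O2, aq NaOH, 0 °C
Reagents that add atoms: hydrogen peroxide, OO
Why: 9-BBN hydroborates the two monosubstituted alkenes at the terminal carbon and leaves the deactivated, hindered C1 carbonyl alone; oxidation of the C–B bonds gives the primary diol (hydroboration–oxidation).

Step 5
Reactants: 10 6,6-bis(3-hydroxypropyl)-5,5-dimethyl-3-(2-methylpropoxy)cyclohex-2-en-1-one
Product: 11 5,5-dimethyl-3-(2-methylpropoxy)-6,6-bis(3-oxopropyl)cyclohex-2-en-1-one
Conditions: Dess–Martin periodinane, NaHCO3, CH2Cl2, 0 °C → rt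
Reagents that add atoms: none
Why: Dess–Martin oxidation of the primary alcohols stops at the aldehyde under buffered, non-basic conditions that avoid aldol reactions of the dialdehyde.

Step 6
Reactants: 11 5,5-dimethyl-3-(2-methylpropoxy)-6,6-bis(3-oxopropyl)cyclohex-2-en-1-one
Product: 12 6,6-bis(3-hydroxybutyl)-5,5-dimethyl-3-(2-methylpropoxy)cyclohex-2-en-1-one (mixture of carbinol diastereomers)
Conditions: MeMgBr, THF, −78 °C; aq NH4Cl
Reagents that add atoms: methylmagnesium bromide, C[Mg]Br
Why: The Grignard reagent adds to the two aldehydes at low temperature far faster than to the vinylogous ester carbonyl, which is flanked by the quaternary C6; the carbinol configuration is of no consequence.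

Step 7
Reactants: 12 6,6-bis(3-hydroxybutyl)-5,5-dimethyl-3-(2-methylpropoxy)cyclohex-2-en-1-one
Product: 13 5,5-dimethyl-3-(2-methylpropoxy)-6,6-bis(3-oxobutyl)cyclohex-2-en-1-one
Conditions: Dess–Martin periodinane, NaHCO3, CH2Cl2, rt
Reagents that add atoms: none
Why: Dess–Martin oxidation of both secondary alcohols gives the achiral diketone, in which the two 3-oxobutyl arms are enantiotopic.

Step 8
Reactants: 13 5,5-dimethyl-3-(2-methylpropoxy)-6,6-bis(3-oxobutyl)cyclohex-2-en-1-one
Product: 14 (6R,8S,9S)-8-acetyl-9-hydroxy-5,5,9-trimethyl-3-(2-methylpropoxy)spiro[5.5]undec-2-en-1-one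
Conditions: 9-amino-9-deoxy-epi-quinine or 9-amino-9-deoxy-epi-quinidine (20 mol %, pseudoenantiomer selected for the drawn configuration), 4-nitrobenzoic acid (40 mol %), toluene, 0 °C → rt
Reagents that add atoms: none
Why: Proposed new method: the primary amine condenses with the ketone of one arm, the enamine on the internal carbon (C8) adds to the ketone of the other arm, which is hydrogen-bonded to the protonated quinuclidine, and hydrolysis of the iminium ion returns the catalyst and the β-hydroxy ketone; the closest known reaction type is the amine-catalysed 6-enolexo aldolization, known in desymmetrizing form for 4-substituted heptanedials but not with a ketone acceptor on such a diketone. Ring B closes by 6-enolexo-exo-trig attack through a chair in which the gem-dimethyl carbon C5 is equatorial, whereas the methyl-side enamine has no six-membered closure onto the other arm. C6 is set by the catalyst's choice between the two enantiotopic arms, C8 by the chair, which places the acetyl group equatorial and cis to C5 (the position that enamine epimerization also favours), and C9 by the hydrogen bond, which should hold the acceptor oxygen equatorial and so give the trans ketol with the C9 methyl axial. The step needs arm-to-arm closure in preference to Hajos–Parrish-type closure of the methyl-side enamine onto C1, and the vinylogous ester secures this, because its carbonyl is a far weaker electrophile than a methyl ketone. It also needs the ketol to survive, so low temperature, a weak acid and early work-up are used to limit dehydration, retro-aldol racemisation and amine exchange at C3.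

Step 9
Reactants: 14 (6R,8S,9S)-8-acetyl-9-hydroxy-5,5,9-trimethyl-3-(2-methylpropoxy)spiro[5.5]undec-2-en-1-one
Product: 15 (6R,8S,9S)-9-hydroxy-5,5,9-trimethyl-3-(2-methylpropoxy)-1-oxospiro[5.5]undec-2-en-8-yl acetate
Conditions: mCPBA, Na2HPO4, CH2Cl2, 0 °C → rt
Reagents that add atoms: 3-chloroperoxybenzoic acid, O=C(OO)c1cccc(Cl)c1
Why: Baeyer–Villiger oxidation, in which the secondary carbon C8 migrates in preference to methyl with retention; the push–pull enol ether of ring A is a poor nucleophile toward the buffered peracid, and removal of the ketone ends the risk of retro-aldol racemisation.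

Step 10
Reactants: 15 (6R,8S,9S)-9-hydroxy-5,5,9-trimethyl-3-(2-methylpropoxy)-1-oxospiro[5.5]undec-2-en-8-yl acetate
Product: 16 (6R,8S,9S)-8,9-dihydroxy-5,5,9-trimethyl-3-(2-methylpropoxy)spiro[5.5]undec-2-en-1-one
Conditions: K2CO3, MeOH, 0 °C
Reagents that add atoms: none
Why: Mild base-catalysed methanolysis frees the secondary alcohol without touching the vinylogous ester, and no stereocentre is involved.

Step 11
Reactants: 16 (6R,8S,9S)-8,9-dihydroxy-5,5,9-trimethyl-3-(2-methylpropoxy)spiro[5.5]undec-2-en-1-one
Product: 17 (6R,8S,9S)-5,5,9-trimethyl-3-(2-methylpropoxy)-1-oxospiro[5.5]undec-2-ene-8,9-diyl sulfate (8,9-cyclic sulfate)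
Conditions: 1,1'-sulfonyldiimidazole, NaH, THF, −20 °C → rt
Reagents that add atoms: 1,1'-sulfonyldiimidazole, O=S(=O)(n1ccnc1)n1ccnc1
Why: Double O-sulfonylation closes the trans-diequatorial 1,2-diol to its cyclic sulfate without an oxidant that would attack ring A; this activates C8 and ties up the tertiary oxygen, so that no pinacol-type shift can occur.

Step 12
Reactants: 17 (6R,8S,9S)-8,9-cyclic sulfate
Product: 19 (6R,8R,9S)-8-bromo-9-hydroxy-5,5,9-trimethyl-3-(2-methylpropoxy)spiro[5.5]undec-2-en-1-one, via lithium bromo sulfate 18 (not isolated)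
Conditions: LiBr, THF, 0 °C → rt; then H2SO4 (cat.), H2O (1 equiv), THF, rt
Reagents that add atoms: lithium bromide, [Li+].[Br-]
Why: A cyclic sulfate reacts like an activated epoxide: bromide opens it by SN2 at the secondary carbon C8 with inversion, so bromine ends axial on the face of C1 (8R), and acid-catalysed hydrolysis of the sulfate monoester then gives the bromohydrin.

Step 13
Reactants: 19 (6R,8R,9S)-8-bromo-9-hydroxy-5,5,9-trimethyl-3-(2-methylpropoxy)spiro[5.5]undec-2-en-1-one
Product: 20 (6R,8R,9R)-8-bromo-9-chloro-5,5,9-trimethyl-3-(2-methylpropoxy)spiro[5.5]undec-2-en-1-one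
Conditions: HCl (4 M in 1,4-dioxane), 4 Å molecular sieves, CH2Cl2, 0 °C → rt
Reagents that add atoms: hydrogen chloride, Cl
Why: The tertiary alcohol ionises in anhydrous HCl (SN1), the axial C8 bromine bridges the C9 cation from its own face (bromonium ion) and chloride opens the bridge at the tertiary carbon from the other face, so chloride ends trans-diaxial to bromine (9R) whichever C9 epimer of 19 is present; the sieves take up the water and protect the enol ether.

Step 14
Reactants: 20 (6R,8R,9R)-8-bromo-9-chloro-5,5,9-trimethyl-3-(2-methylpropoxy)spiro[5.5]undec-2-en-1-one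
Product: 22 (4S,6R,8R,9R)-4,8-dibromo-9-chloro-5,5,9-trimethyl-3-(2-methylpropoxy)spiro[5.5]undec-2-en-1-one, via lithium dienolate 21 (not isolated)
Conditions: LiN(i-Pr)2, THF, −78 °C; then N-bromosuccinimide, −78 °C; quench cold
Reagents that add atoms: N-bromosuccinimide, O=C1CCC(=O)N1Br
Why: With C6 quaternary, the base can remove only a γ-proton from C4, and the extended enolate reacts at C4 with the vinylogous ester kept intact (γ-functionalisation of a 3-alkoxy enone); the axial C8 bromine forces the C1 oxygen toward C10 and so fixes the ring A half-chair in which the pseudoaxial C5 methyl shields the face of C11, so under kinetic control bromine should enter on the face of C7 (4S).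

Step 15
Reactants: 22 (4S,6R,8R,9R)-4,8-dibromo-9-chloro-5,5,9-trimethyl-3-(2-methylpropoxy)spiro[5.5]undec-2-en-1-one
Product: 24 (4S,6S,8R,9R)-4,8-dibromo-9-chloro-5,5,9-trimethyl-1-methylidenespiro[5.5]undecan-3-one, via dienol ether 23 (not isolated)
Conditions: Cp2TiMe2, toluene, 65 °C, dark; then oxalic acid, THF/H2O, 0 °C
Reagents that add atoms: dimethyltitanocene (Cp2TiMe2), C[Ti](C)(C1C=CC=C1)C1C=CC=C1; water, O
Why: The titanium methylidene formed from Cp2TiMe2 methylenates the hindered, ester-like C1 carbonyl without base (Petasis olefination), and kinetic protonation of the dienol ether at C2 followed by hydrolysis gives the β,γ-unsaturated ketone with the alkene exocyclic; mild acid and short contact keep the alkene and C4 from equilibrating.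

Step 16
Reactants: 24 (4S,6S,8R,9R)-4,8-dibromo-9-chloro-5,5,9-trimethyl-1-methylidenespiro[5.5]undecan-3-one
Product: 25 (3R,4S,6S,8R,9R)-4,8-dibromo-9-chloro-5,5,9-trimethyl-1-methylidenespiro[5.5]undecan-3-ol
Conditions: i-Bu2AlH, CH2Cl2, −78 °C; aq potassium sodium tartrate
Reagents that add atoms: none
Why: Hydride should be delivered to the C3 carbonyl on the face opposite to the C4–Br bond (Felkin–Anh polar control), which gives the cis-bromohydrin (3R); at −78 °C the hydride does not displace halide and C4 does not epimerise.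

**Compound list**
1 | dimedone (5,5-dimethylcyclohexane-1,3-dione) | CC1(C)CC(=O)CC(=O)C1 | starting material
2 | 2-methylpropan-1-ol | CC(C)CO | starting material
3 | 5,5-dimethyl-3-(2-methylpropoxy)cyclohex-2-en-1-one | CC(C)COC1=CC(=O)CC(C)(C)C1 | intermediate
4 | allyl bromide (3-bromoprop-1-ene) | C=CCBr | starting material
5 | lithium enolate of 3 (C1–O–Li, C1=C6) | [Li]OC1=CC(C)(C)CC(OCC(C)C)=C1 | intermediate
6 | 5,5-dimethyl-3-(2-methylpropoxy)-6-(prop-2-en-1-yl)cyclohex-2-en-1-one (racemic) | C=CCC1C(=O)C=C(OCC(C)C)CC1(C)C | intermediate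
7 | lithium enolate of 6 (C1–O–Li, C1=C6) | [Li]OC1=C(CC=C)C(C)(C)CC(OCC(C)C)=C1 | intermediate
8 | 5,5-dimethyl-3-(2-methylpropoxy)-6,6-di(prop-2-en-1-yl)cyclohex-2-en-1-one | C=CCC1(CC=C)C(=O)C=C(OCC(C)C)CC1(C)C | intermediate
9 | 6,6-bis[3-(9-borabicyclo[3.3.1]nonan-9-yl)propyl]-5,5-dimethyl-3-(2-methylpropoxy)cyclohex-2-en-1-one | CC(C)COC1=CC(=O)C(CCCB2C3CCCC2CCC3)(CCCB2C3CCCC2CCC3)C(C)(C)C1 | intermediate
10 | 6,6-bis(3-hydroxypropyl)-5,5-dimethyl-3-(2-methylpropoxy)cyclohex-2-en-1-one | CC(C)COC1=CC(=O)C(CCCO)(CCCO)C(C)(C)C1 | intermediate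
11 | 5,5-dimethyl-3-(2-methylpropoxy)-6,6-bis(3-oxopropyl)cyclohex-2-en-1-one | CC(C)COC1=CC(=O)C(CCC=O)(CCC=O)C(C)(C)C1 | intermediate
12 | 6,6-bis(3-hydroxybutyl)-5,5-dimethyl-3-(2-methylpropoxy)cyclohex-2-en-1-one (diastereomer mixture) | CC(C)COC1=CC(=O)C(CCC(C)O)(CCC(C)O)C(C)(C)C1 | intermediate
13 | 5,5-dimethyl-3-(2-methylpropoxy)-6,6-bis(3-oxobutyl)cyclohex-2-en-1-one | CC(=O)CCC1(CCC(C)=O)C(=O)C=C(OCC(C)C)CC1(C)C | intermediate
14 | (6R,8S,9S)-8-acetyl-9-hydroxy-5,5,9-trimethyl-3-(2-methylpropoxy)spiro[5.5]undec-2-en-1-one | O=C1C=C(OCC(C)C)CC(C)(C)[C@]12CC[C@](C)(O)[C@@H](C(C)=O)C2 | intermediate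
15 | (6R,8S,9S)-9-hydroxy-5,5,9-trimethyl-3-(2-methylpropoxy)-1-oxospiro[5.5]undec-2-en-8-yl acetate | O=C1C=C(OCC(C)C)CC(C)(C)[C@]12CC[C@](C)(O)[C@@H](OC(C)=O)C2 | intermediate
16 | (6R,8S,9S)-8,9-dihydroxy-5,5,9-trimethyl-3-(2-methylpropoxy)spiro[5.5]undec-2-en-1-one | O=C1C=C(OCC(C)C)CC(C)(C)[C@]12CC[C@](C)(O)[C@@H](O)C2 | intermediate
17 | (6R,8S,9S)-5,5,9-trimethyl-3-(2-methylpropoxy)-1-oxospiro[5.5]undec-2-ene-8,9-diyl sulfate (cyclic sulfate) | O=C1C=C(OCC(C)C)CC(C)(C)[C@]12CC[C@]3(C)OS(=O)(=O)O[C@H]3C2 | intermediate
18 | lithium (6R,8R,9S)-8-bromo-5,5,9-trimethyl-3-(2-methylpropoxy)-1-oxospiro[5.5]undec-2-en-9-yl sulfate | O=C1C=C(OCC(C)C)CC(C)(C)[C@]12CC[C@](C)(OS(=O)(=O)[O-])[C@H](Br)C2.[Li+] | intermediate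
19 | (6R,8R,9S)-8-bromo-9-hydroxy-5,5,9-trimethyl-3-(2-methylpropoxy)spiro[5.5]undec-2-en-1-one | O=C1C=C(OCC(C)C)CC(C)(C)[C@]12CC[C@](C)(O)[C@H](Br)C2 | intermediate
20 | (6R,8R,9R)-8-bromo-9-chloro-5,5,9-trimethyl-3-(2-methylpropoxy)spiro[5.5]undec-2-en-1-one | O=C1C=C(OCC(C)C)CC(C)(C)[C@]12CC[C@@](C)(Cl)[C@H](Br)C2 | intermediate
21 | lithium dienolate of 20 (C1–O–Li, C1=C2, C3=C4) | [Li]OC1=CC(OCC(C)C)=CC(C)(C)[C@]12CC[C@@](C)(Cl)[C@H](Br)C2 | intermediate
22 | (4S,6R,8R,9R)-4,8-dibromo-9-chloro-5,5,9-trimethyl-3-(2-methylpropoxy)spiro[5.5]undec-2-en-1-one | O=C1C=C(OCC(C)C)[C@@H](Br)C(C)(C)[C@]12CC[C@@](C)(Cl)[C@H](Br)C2 | intermediate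
23 | (4S,6S,8R,9R)-4,8-dibromo-9-chloro-5,5,9-trimethyl-1-methylidene-3-(2-methylpropoxy)spiro[5.5]undec-2-ene | C=C1C=C(OCC(C)C)[C@@H](Br)C(C)(C)[C@]12CC[C@@](C)(Cl)[C@H](Br)C2 | intermediate
24 | (4S,6S,8R,9R)-4,8-dibromo-9-chloro-5,5,9-trimethyl-1-methylidenespiro[5.5]undecan-3-one | C=C1CC(=O)[C@@H](Br)C(C)(C)[C@]12CC[C@@](C)(Cl)[C@H](Br)C2 | intermediate
25 | (3R,4S,6S,8R,9R)-4,8-dibromo-9-chloro-5,5,9-trimethyl-1-methylidenespiro[5.5]undecan-3-ol | C=C1C[C@@H](O)[C@@H](Br)C(C)(C)[C@]12CC[C@@](C)(Cl)[C@H](Br)C2 | target

**Step count**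
Total steps: 16. Longest linear sequence: 16 steps (from dimedone).

**Steps most likely to fail**

Step 8 (desymmetrizing aldol).
- What may go wrong: the catalyst may not tell the two arms apart, the methyl-side enamine may close onto C1, the amine may be consumed by exchange at C3, or the ketol may dehydrate or revert and lose its configuration.

Step 12 (bromide opening at C8).
- What may go wrong: bromide has to enter axially past C1, so the opening may be slow, and ionisation at the tertiary C9–O bond or elimination may take over.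
- Fallback (sets out from 16, comes back at 20): the hindered SN2 on the trans-fused sulfate is replaced by a trans-diaxial epoxide opening.
- Garegg–Samuelsson deoxygenation of 16 (PPh3, I2, imidazole, toluene, reflux) would give the alkene F1, and mCPBA the epoxide F2.
- Li2NiBr4 in THF should open it at the secondary C8 in the trans-diaxial sense to give the bromohydrin F3, the C9 epimer of 19.
- HCl as in step 13 would then give 20 with retention at C9 through the same bromonium ion.

Step 14 (γ-bromination at C4).
- What may go wrong: the extended enolate may be brominated at C2 instead of C4, the amide base may remove hydrogen halide from ring B, or equilibration through the enolate may erode the C4 configuration.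
- Fallback (sets out from 20, comes back at 22, no new compound): radical allylic bromination (N-bromosuccinimide, AIBN, PhCF3, 80 °C) substitutes the only allylic CH2 of ring A without base; bromine transfer to the allylic radical should again occur anti to the pseudoaxial C5 methyl.

**Further compounds**
F1 | step 12 | (6R)-5,5,9-trimethyl-3-(2-methylpropoxy)spiro[5.5]undeca-2,8-dien-1-one | O=C1C=C(OCC(C)C)CC(C)(C)[C@]12CCC(C)=CC2
F2 | step 12 | (6R,8S,9R)-8,9-epoxy-5,5,9-trimethyl-3-(2-methylpropoxy)spiro[5.5]undec-2-en-1-one | O=C1C=C(OCC(C)C)CC(C)(C)[C@]12CC[C@@]3(C)O[C@H]3C2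
F3 | step 12 | (6R,8R,9R)-8-bromo-9-hydroxy-5,5,9-trimethyl-3-(2-methylpropoxy)spiro[5.5]undec-2-en-1-one | O=C1C=C(OCC(C)C)CC(C)(C)[C@]12CC[C@@](C)(O)[C@H](Br)C2
F0 | step 14 | none | none
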